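**Retrosynthetic overview**

1. The target is read as units A–B–C–D from the top. The three C4–C8 interflavan bonds are disconnected (Lewis-acid Friedel–Crafts couplings of 4-alkoxyflavans, built in the order C–D, then B, then A). Unit A enters as its 8-bromo derivative, and the bromine and the 22 benzyl ethers fall last in one hydrogenolysis.
2. Units A, B and C all come from one building block, penta-O-benzyl-epigallocatechin 13; unit D comes from (−)-epicatechin.
3. The pyran ring of 13 (O1, C2, C3, C4, C4a, C8a; it becomes ring C of unit B, and of units A and C) is made by ring expansion. A 2,3-cis 2-aryl-3-(hydroxymethyl)-2,3-dihydrobenzofuran (ring O1, C2, C3, C4a, C8a; C4 exocyclic on C3) undergoes a 1,2-shift of the aryl carbon C4a from C3 to C4 through a phenonium ion.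
4. Enabling feature: C4a lies on the phloroglucinol ring A between the O1-bearing C8a and the C5 oxygen, and para to the C7 oxygen, so it can bridge C3 and C4; the less strained six-membered ester is the thermodynamic sink.
5. Ring order: oxirane (cis-glycidate) → dihydrofuran (aryloxide opening, then Friedel–Crafts closure at the α-carbon) → pyran (expansion) → three interflavan bonds.

Key step: step 6

Remark: every flavan unit is taken as 2R,3R with each interflavan bond trans to the neighbouring 3-oxygen, as read from the SMILES; in the Why lines atoms carry flavan numbering (O1, C2, C3, C4, C4a, C8a), also in the ring-contracted precursors.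

**Route**

Step 1
Reactants: 1 3,4,5-tris(benzyloxy)benzaldehyde; 2 ethyl 2-(diphenoxyphosphoryl)acetate
Product: 3 ethyl (Z)-3-[3,4,5-tris(benzyloxy)phenyl]prop-2-enoate
Conditions: 2, NaH, THF, −78 °C; then 1, −78 → 0 °C
Reagents that add atoms: none
Why: Z-selective Horner–Wadsworth–Emmons olefination, in which the electron-poor diaryl phosphonate collapses fast from the kinetically formed adduct, so the aromatic aldehyde should give the cis-cinnamate needed for a cis-epoxide (no stereocentre is formed).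

Step 2
Reactants: 3 ethyl (Z)-3-[3,4,5-tris(benzyloxy)phenyl]prop-2-enoate
Product: 4 ethyl (2S,3S)-3-[3,4,5-tris(benzyloxy)phenyl]oxirane-2-carboxylate (cis-glycidate)
Conditions: (S,S)-[N,N'-bis(3,5-di-tert-butylsalicylidene)cyclohexane-1,2-diaminato]manganese chloride (trivalent manganese; 8 mol %), 4-phenylpyridine N-oxide, aq. NaOCl (pH 11), CH2Cl2, 0 °C
Reagents that add atoms: sodium hypochlorite, [Na+].[O-]Cl
Why: Jacobsen–Katsuki epoxidation, for which cis-cinnamate esters are a well-behaved substrate class; the chiral salen ligand chooses the alkene face and so sets both stereocentres (2S,3S) by catalyst control.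

Step 3
Reactants: 4 ethyl (2S,3S)-3-[3,4,5-tris(benzyloxy)phenyl]oxirane-2-carboxylate; 5 3,5-bis(benzyloxy)phenol
Product: 6 ethyl (2S,3R)-3-[3,5-bis(benzyloxy)phenoxy]-2-hydroxy-3-[3,4,5-tris(benzyloxy)phenyl]propanoate
Conditions: 5 (1.2 equiv), Cs2CO3 (0.3 equiv), DMF, 50 °C
Reagents that add atoms: none
Why: SN2 opening of a 3-arylglycidic ester by an aryloxide, which takes place at the benzylic carbon with inversion (giving 3R, the later C2 of the flavan), while the C2 oxygen and its configuration are untouched.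

Step 4
Reactants: 6 ethyl (2S,3R)-3-[3,5-bis(benzyloxy)phenoxy]-2-hydroxy-3-[3,4,5-tris(benzyloxy)phenyl]propanoate
Product: 8 ethyl (2S,3R)-4,6-bis(benzyloxy)-2-[3,4,5-tris(benzyloxy)phenyl]-2,3-dihydro-1-benzofuran-3-carboxylate (2-aryl and 3-ester cis), via triflate 7 (not isolated)
Conditions: Tf2O (1.1 equiv), 2,6-di-tert-butyl-4-methylpyridine, CH2Cl2, −78 → 0 °C
Reagents that add atoms: none
Why: stereospecific intramolecular Friedel–Crafts alkylation by an α-sulfonyloxy ester (SN2 with inversion, 5-exo-tet), in which the ortho carbon of the phloroglucinol ether (the two ortho positions are equivalent) displaces a triflate that cannot ionise next to the ester, so the new centre is set by inversion and the ring is 2,3-cis.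

Step 5
Reactants: 8 ethyl (2S,3R)-4,6-bis(benzyloxy)-2-[3,4,5-tris(benzyloxy)phenyl]-2,3-dihydro-1-benzofuran-3-carboxylate
Product: 9 [(2S,3S)-4,6-bis(benzyloxy)-2-[3,4,5-tris(benzyloxy)phenyl]-2,3-dihydro-1-benzofuran-3-yl]methanol (2-aryl and 3-CH2OH cis)
Conditions: i-Bu2AlH (2.5 equiv), CH2Cl2, −78 → −20 °C
Reagents that add atoms: none
Why: aluminium hydride reduction of the ester to the primary alcohol under non-basic conditions, so the epimerisable cis centre next to the ester is carried through and no new stereocentre is formed.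

Step 6
Reactants: 9 [(2S,3S)-4,6-bis(benzyloxy)-2-[3,4,5-tris(benzyloxy)phenyl]-2,3-dihydro-1-benzofuran-3-yl]methanol
Product: 13 (2R,3R)-5,7-bis(benzyloxy)-2-[3,4,5-tris(benzyloxy)phenyl]chroman-3-ol (penta-O-benzyl-(−)-epigallocatechin), via trifluoroacetate 10 (not isolated), via phenonium ion pair 11 (not isolated), via ring-expanded trifluoroacetate 12 (not isolated)
Conditions: (CF3CO)2O (1.05 equiv), 2,6-lutidine, CH2Cl2, 0 °C; then (CF3)2CHOH, 2,6-lutidine (0.2 equiv), 45 °C; then K2CO3, MeOH, 0 °C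
Reagents that add atoms: trifluoroacetic anhydride, O=C(OC(=O)C(F)(F)F)C(F)(F)F
Why: Proposed new method: the primary trifluoroacetate 10 should ionise in the strongly ionising, weakly nucleophilic fluoro alcohol with participation of the aryl carbon C4a, whose ring carries oxygen at both ortho positions (O1 on C8a, the C5 ether) and at the para position (C7), to give the bridged spiro-cyclopropane arenium (phenonium) ion pair 11; return of trifluoroacetate to C4 only regenerates 10, whereas return to the secondary carbon C3 breaks the C3–C4a bond with inversion and leaves C4 bonded to C4a, so the dihydrofuran ring (O1, C2, C3, C4a, C8a) becomes the pyran ring (O1, C2, C3, C4, C4a, C8a) in ester 12, which methanolysis at the acyl carbon turns into 13 without touching the C3–O bond. The closest known reaction types are phenonium-ion solvolysis of 2-arylalkyl esters, the interconversion of 3-(halomethyl)indolines and 3-halotetrahydroquinolines through spiro-cyclopropyl cyclohexadienones, the trifluoroacetate-mediated, thermodynamically controlled ring expansion of 2-(hydroxymethyl)pyrrolidines through aziridinium ions and, read backwards, the aryl-assisted ring contraction of flavan-3-yl sulfonates. The six-membered ring is not closed by a separate cyclisation: C4a bridges to C4 in a 3-exo-tet sense and the cyclopropane then opens at C3. C2 is not involved and C3 is set by substrate control, because the nucleophile must enter anti to the departing C4a, so the 2,3-cis relation of 9 is transferred to the 2,3-cis (2R,3R) flavan. The step needs capture at C3 to win over capture at C4, which kinetics may not favour because the C4–C4a bond of 11 is the better aligned and less hindered one; a reversible nucleofuge is therefore used, so that the mixture drains to the less strained six-membered ester 12 (10 carries the strain of the five-membered ring and an eclipsed cis pair), which re-ionises only from its minor conformer with an equatorial ester. Mild, buffered conditions and only a slight excess of anhydride are chosen to keep O1-assisted ionisation at C3, loss of the C2 hydrogen and C-acylation of the electron-rich rings slow.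

Step 7
Reactants: 13 (2R,3R)-5,7-bis(benzyloxy)-2-[3,4,5-tris(benzyloxy)phenyl]chroman-3-ol
Product: 14 (2R,3R,4S)-5,7-bis(benzyloxy)-4-(2-ethoxyethoxy)-2-[3,4,5-tris(benzyloxy)phenyl]chroman-3-ol (4β-ether; 3,4-trans)
Conditions: DDQ (2 equiv), 2-ethoxyethanol, CH2Cl2, 25 °C
Reagents that add atoms: 2-ethoxyethanol, CCOCCO
Why: DDQ oxidation at the benzylic C4 of an O-benzylated flavan-3-ol with capture by the alcohol, a standard activation of this substrate class; the alcohol adds trans to the axial 3-hydroxyl (substrate control, 4β) and the benzyl ethers are not oxidised.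

Step 8
Reactants: 14 (2R,3R,4S)-5,7-bis(benzyloxy)-4-(2-ethoxyethoxy)-2-[3,4,5-tris(benzyloxy)phenyl]chroman-3-ol; 15 3,4,5-tris(benzyloxy)benzoic acid
Product: 16 (2R,3R,4S)-5,7-bis(benzyloxy)-4-(2-ethoxyethoxy)-2-[3,4,5-tris(benzyloxy)phenyl]chroman-3-yl 3,4,5-tris(benzyloxy)benzoate
Conditions: 15, DCC, DMAP, CH2Cl2, 25 °C
Reagents that add atoms: none
Why: Steglich esterification of the secondary 3-hydroxyl under neutral conditions, which the acid-labile 4-ether survives and which touches no stereocentre.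

Step 9
Reactants: 17 (−)-epicatechin
Product: 18 (2R,3R)-5,7-bis(benzyloxy)-2-[3,4-bis(benzyloxy)phenyl]chroman-3-ol (tetra-O-benzyl-(−)-epicatechin)
Conditions: BnBr (4.4 equiv), K2CO3, DMF, 0 → 25 °C
Reagents that add atoms: benzyl bromide, BrCc1ccccc1
Why: Williamson etherification of the four phenols only (carbonate does not deprotonate the aliphatic 3-hydroxyl), run cold so that C2 is not epimerised by base.

Step 10
Reactants: 16 galloylated 4-ether electrophile (unit C); 18 tetra-O-benzyl-(−)-epicatechin (unit D)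
Product: 20 dodeca-O-benzyl epigallocatechin-3-O-gallate-(4β→8)-epicatechin (3-OH of unit D free), via C4 cation 19 (not isolated)
Conditions: 18 (4 equiv), Me3SiOTf (0.2 equiv), CH2Cl2, −78 °C
Reagents that add atoms: none
Why: Lewis-acid-promoted Friedel–Crafts coupling of a 4-alkoxyflavan with an O-benzylated flavan-3-ol, which is known to go at C8 of the nucleophile; the 3-O-galloyl group and the 2-aryl group shield the α-face of cation 19, so the new C4 centre is formed 3,4-trans (4β) by substrate control, and the excess of 18 suppresses self-condensation of 16.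

Step 11
Reactants: 14 4-ether electrophile (unit B); 20 protected C–D dimer
Product: 22 heptadeca-O-benzyl epigallocatechin-(4β→8)-epigallocatechin-3-O-gallate-(4β→8)-epicatechin (3-OH of units B and D free), via C4 cation 21 (not isolated)
Conditions: 20 (1.3 equiv), Me3SiOTf (0.2 equiv), CH2Cl2, −78 → −40 °C
Reagents that add atoms: none
Why: the same Friedel–Crafts coupling type, expected at C8 of unit C because only that phloroglucinol ring of 20 still has a free C8; attack on cation 21 anti to the axial 3-hydroxyl and the 2-aryl group sets the new C4 centre 4β.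

Step 12
Reactants: 14 (2R,3R,4S)-5,7-bis(benzyloxy)-4-(2-ethoxyethoxy)-2-[3,4,5-tris(benzyloxy)phenyl]chroman-3-ol
Product: 23 (2R,3R,4S)-5,7-bis(benzyloxy)-8-bromo-4-(2-ethoxyethoxy)-2-[3,4,5-tris(benzyloxy)phenyl]chroman-3-ol (8-bromo chain terminator for unit A)
Conditions: N-bromosuccinimide (1.0 equiv), CH2Cl2, −20 °C
Reagents that add atoms: N-bromosuccinimide, O=C1CCC(=O)N1Br
Why: electrophilic aromatic bromination, which for O-benzylated flavan-3-ols goes at C8 of the phloroglucinol ring (ortho to O1 and the C7 ether, para to the C5 ether) and not at the more hindered C6 between two benzyloxy groups; the neutral conditions leave the acid-labile 4-ether and all stereocentres untouched and no stereocentre is formed.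

Step 13
Reactants: 23 8-bromo 4-ether electrophile (unit A); 22 protected B–C–D trimer
Product: 25 docosa-O-benzyl 8-bromo derivative of the target (bromine on C8 of unit A; 3-OH of units A, B and D free), via 8-bromo C4 cation 24 (not isolated)
Conditions: 23 (1.5 equiv), Me3SiOTf (0.2 equiv), CH2Cl2, −78 → −40 °C
Reagents that add atoms: none
Why: the same Friedel–Crafts coupling type at the free C8 of the top unit B of 22; the bromine on C8 of the electrophile keeps it from acting as a nucleophile, so the excess of chain terminator cannot oligomerise, and attack on cation 24 anti to the 3-hydroxyl and the 2-aryl group sets the new C4 centre 4β.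

Step 14
Reactants: 25 protected 8-bromo tetramer
Product: 26 target
Conditions: H2 (1 atm), Pd(OH)2 on carbon, NaOAc (1.5 equiv), THF/MeOH/H2O, 25 °C
Reagents that add atoms: none
Why: global hydrogenolysis of the 22 benzyl ethers together with hydrodehalogenation of the C8 aryl bromide in one operation; the acetate buffer takes up the hydrogen bromide so that the acid-labile interflavan bonds are not cleaved, and the gallate ester and all stereocentres are untouched.

**Compound list**

1 | 3,4,5-tris(benzyloxy)benzaldehyde | O=Cc1cc(OCc2ccccc2)c(OCc2ccccc2)c(OCc2ccccc2)c1 | starting material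
2 | ethyl 2-(diphenoxyphosphoryl)acetate | CCOC(=O)CP(=O)(Oc1ccccc1)Oc1ccccc1 | starting material
3 | ethyl (Z)-3-[3,4,5-tris(benzyloxy)phenyl]prop-2-enoate | CCOC(=O)/C=C\c1cc(OCc2ccccc2)c(OCc2ccccc2)c(OCc2ccccc2)c1 | intermediate
4 | ethyl (2S,3S)-3-[3,4,5-tris(benzyloxy)phenyl]oxirane-2-carboxylate (cis) | CCOC(=O)[C@H]1O[C@H]1c1cc(OCc2ccccc2)c(OCc2ccccc2)c(OCc2ccccc2)c1 | intermediate
5 | 3,5-bis(benzyloxy)phenol | Oc1cc(OCc2ccccc2)cc(OCc2ccccc2)c1 | starting material
6 | ethyl (2S,3R)-3-[3,5-bis(benzyloxy)phenoxy]-2-hydroxy-3-[3,4,5-tris(benzyloxy)phenyl]propanoate | CCOC(=O)[C@@H](O)[C@H](Oc1cc(OCc2ccccc2)cc(OCc2ccccc2)c1)c1cc(OCc2ccccc2)c(OCc2ccccc2)c(OCc2ccccc2)c1 | intermediate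
7 | 2-O-trifluoromethanesulfonate of 6 (configuration as in 6) | CCOC(=O)[C@@H](OS(=O)(=O)C(F)(F)F)[C@H](Oc1cc(OCc2ccccc2)cc(OCc2ccccc2)c1)c1cc(OCc2ccccc2)c(OCc2ccccc2)c(OCc2ccccc2)c1 | intermediate
8 | ethyl (2S,3R)-4,6-bis(benzyloxy)-2-[3,4,5-tris(benzyloxy)phenyl]-2,3-dihydro-1-benzofuran-3-carboxylate (2,3-cis) | CCOC(=O)[C@@H]1c2c(OCc3ccccc3)cc(OCc3ccccc3)cc2O[C@@H]1c1cc(OCc2ccccc2)c(OCc2ccccc2)c(OCc2ccccc2)c1 | intermediate
9 | [(2S,3S)-4,6-bis(benzyloxy)-2-[3,4,5-tris(benzyloxy)phenyl]-2,3-dihydro-1-benzofuran-3-yl]methanol (2,3-cis) | OC[C@@H]1c2c(OCc3ccccc3)cc(OCc3ccccc3)cc2O[C@@H]1c1cc(OCc2ccccc2)c(OCc2ccccc2)c(OCc2ccccc2)c1 | intermediate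
10 | trifluoroacetate of 9 (2S,3S) | O=C(OC[C@@H]1c2c(OCc3ccccc3)cc(OCc3ccccc3)cc2O[C@@H]1c1cc(OCc2ccccc2)c(OCc2ccccc2)c(OCc2ccccc2)c1)C(F)(F)F | intermediate
11 | phenonium ion pair: spiro-cyclopropane arenium cation in which C4a bridges C3 and C4 on the face that carried the CH2 group, drawn as its C5 oxocarbenium form, with trifluoroacetate counter-ion | C1[C@H]2[C@@H](c4cc(OCc5ccccc5)c(OCc5ccccc5)c(OCc5ccccc5)c4)OC3=CC(OCc4ccccc4)=CC(=[O+]Cc4ccccc4)[C@]123.[O-]C(=O)C(F)(F)F | intermediate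
12 | (2R,3R)-5,7-bis(benzyloxy)-2-[3,4,5-tris(benzyloxy)phenyl]chroman-3-yl trifluoroacetate | O=C(O[C@@H]1Cc2c(OCc3ccccc3)cc(OCc3ccccc3)cc2O[C@@H]1c1cc(OCc2ccccc2)c(OCc2ccccc2)c(OCc2ccccc2)c1)C(F)(F)F | intermediate
13 | (2R,3R)-5,7-bis(benzyloxy)-2-[3,4,5-tris(benzyloxy)phenyl]chroman-3-ol (penta-O-benzyl-(−)-epigallocatechin) | O[C@@H]1Cc2c(OCc3ccccc3)cc(OCc3ccccc3)cc2O[C@@H]1c1cc(OCc2ccccc2)c(OCc2ccccc2)c(OCc2ccccc2)c1 | intermediate
14 | (2R,3R,4S)-5,7-bis(benzyloxy)-4-(2-ethoxyethoxy)-2-[3,4,5-tris(benzyloxy)phenyl]chroman-3-ol (4β-ether) | O[C@@H]1[C@@H](OCCOCC)c2c(OCc3ccccc3)cc(OCc3ccccc3)cc2O[C@@H]1c1cc(OCc2ccccc2)c(OCc2ccccc2)c(OCc2ccccc2)c1 | intermediate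
15 | 3,4,5-tris(benzyloxy)benzoic acid | OC(=O)c1cc(OCc2ccccc2)c(OCc2ccccc2)c(OCc2ccccc2)c1 | starting material
16 | (2R,3R,4S)-5,7-bis(benzyloxy)-4-(2-ethoxyethoxy)-2-[3,4,5-tris(benzyloxy)phenyl]chroman-3-yl 3,4,5-tris(benzyloxy)benzoate | O=C(O[C@@H]1[C@@H](OCCOCC)c2c(OCc3ccccc3)cc(OCc3ccccc3)cc2O[C@@H]1c1cc(OCc2ccccc2)c(OCc2ccccc2)c(OCc2ccccc2)c1)c1cc(OCc2ccccc2)c(OCc2ccccc2)c(OCc2ccccc2)c1 | intermediate
17 | (−)-epicatechin, (2R,3R) | O[C@@H]1Cc2c(O)cc(O)cc2O[C@@H]1c1ccc(O)c(O)c1 | starting material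
18 | (2R,3R)-5,7-bis(benzyloxy)-2-[3,4-bis(benzyloxy)phenyl]chroman-3-ol (tetra-O-benzyl-(−)-epicatechin) | O[C@@H]1Cc2c(OCc3ccccc3)cc(OCc3ccccc3)cc2O[C@@H]1c1ccc(OCc2ccccc2)c(OCc2ccccc2)c1 | intermediate
19 | C4 benzylic cation from 16 (2R,3R), triflate salt | O=C(O[C@@H]1[CH+]c2c(OCc3ccccc3)cc(OCc3ccccc3)cc2O[C@@H]1c1cc(OCc2ccccc2)c(OCc2ccccc2)c(OCc2ccccc2)c1)c1cc(OCc2ccccc2)c(OCc2ccccc2)c(OCc2ccccc2)c1.[O-]S(=O)(=O)C(F)(F)F | intermediate
20 | protected C–D dimer: dodeca-O-benzyl epigallocatechin-3-O-gallate-(4β→8)-epicatechin | O=C(O[C@@H]1[C@@H](c2c(OCc4ccccc4)cc(OCc4ccccc4)c3c2O[C@H](c2ccc(OCc4ccccc4)c(OCc4ccccc4)c2)[C@H](O)C3)c2c(OCc3ccccc3)cc(OCc3ccccc3)cc2O[C@@H]1c1cc(OCc2ccccc2)c(OCc2ccccc2)c(OCc2ccccc2)c1)c1cc(OCc2ccccc2)c(OCc2ccccc2)c(OCc2ccccc2)c1 | intermediate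
21 | C4 benzylic cation from 14 (2R,3R), triflate salt | O[C@@H]1[CH+]c2c(OCc3ccccc3)cc(OCc3ccccc3)cc2O[C@@H]1c1cc(OCc2ccccc2)c(OCc2ccccc2)c(OCc2ccccc2)c1.[O-]S(=O)(=O)C(F)(F)F | intermediate
22 | protected B–C–D trimer: heptadeca-O-benzyl epigallocatechin-(4β→8)-epigallocatechin-3-O-gallate-(4β→8)-epicatechin | O=C(O[C@@H]1[C@@H](c2c(OCc4ccccc4)cc(OCc4ccccc4)c3c2O[C@H](c2ccc(OCc4ccccc4)c(OCc4ccccc4)c2)[C@H](O)C3)c2c(OCc3ccccc3)cc(OCc3ccccc3)c([C@H]3c4c(OCc5ccccc5)cc(OCc5ccccc5)cc4O[C@H](c4cc(OCc5ccccc5)c(OCc5ccccc5)c(OCc5ccccc5)c4)[C@@H]3O)c2O[C@@H]1c1cc(OCc2ccccc2)c(OCc2ccccc2)c(OCc2ccccc2)c1)c1cc(OCc2ccccc2)c(OCc2ccccc2)c(OCc2ccccc2)c1 | intermediate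
23 | (2R,3R,4S)-5,7-bis(benzyloxy)-8-bromo-4-(2-ethoxyethoxy)-2-[3,4,5-tris(benzyloxy)phenyl]chroman-3-ol (8-bromo derivative of 14) | O[C@@H]1[C@@H](OCCOCC)c2c(OCc3ccccc3)cc(OCc3ccccc3)c(Br)c2O[C@@H]1c1cc(OCc2ccccc2)c(OCc2ccccc2)c(OCc2ccccc2)c1 | intermediate
24 | 8-bromo C4 benzylic cation from 23 (2R,3R), triflate salt | O[C@@H]1[CH+]c2c(OCc3ccccc3)cc(OCc3ccccc3)c(Br)c2O[C@@H]1c1cc(OCc2ccccc2)c(OCc2ccccc2)c(OCc2ccccc2)c1.[O-]S(=O)(=O)C(F)(F)F | intermediate
25 | protected 8-bromo tetramer (bromine on C8 of unit A) | O=C(O[C@@H]1[C@@H](c2c(OCc4ccccc4)cc(OCc4ccccc4)c3c2O[C@H](c2ccc(OCc4ccccc4)c(OCc4ccccc4)c2)[C@H](O)C3)c2c(OCc3ccccc3)cc(OCc3ccccc3)c([C@H]3c4c(OCc7ccccc7)cc(OCc7ccccc7)c([C@H]5c6c(OCc7ccccc7)cc(OCc7ccccc7)c(Br)c6O[C@H](c6cc(OCc7ccccc7)c(OCc7ccccc7)c(OCc7ccccc7)c6)[C@@H]5O)c4O[C@H](c4cc(OCc5ccccc5)c(OCc5ccccc5)c(OCc5ccccc5)c4)[C@@H]3O)c2O[C@@H]1c1cc(OCc2ccccc2)c(OCc2ccccc2)c(OCc2ccccc2)c1)c1cc(OCc2ccccc2)c(OCc2ccccc2)c(OCc2ccccc2)c1 | intermediate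
26 | target | O=C(O[C@@H]1[C@@H](c2c(O)cc(O)c3c2O[C@H](c2ccc(O)c(O)c2)[C@H](O)C3)c2c(O)cc(O)c([C@H]3c4c(O)cc(O)c([C@H]5c6c(O)cc(O)cc6O[C@H](c6cc(O)c(O)c(O)c6)[C@@H]5O)c4O[C@H](c4cc(O)c(O)c(O)c4)[C@@H]3O)c2O[C@@H]1c1cc(O)c(O)c(O)c1)c1cc(O)c(O)c(O)c1 | target

**Step count and risks**

Total steps: 14. Longest linear sequence: 12 steps (1 → 3 → 4 → 6 → 8 → 9 → 13 → 14 → 16 → 20 → 22 → 25 → 26, that is steps 1–8, 10, 11, 13 and 14). The benzylation of epicatechin (step 9) and the bromination of 14 (step 12) are side branches.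

Steps most likely to fail:

1. Step 6 (Proposed new method). The bridged ion may return only to the primary carbon so that no net expansion occurs. The ring-expanded ester may re-ionise with help of O1 and lose the C2 configuration. The C2 hydrogen may be lost by elimination. The fallback uses known chemistry, sets out from 6 and comes back at 13. Reduction of 6 with LiBH4 should give the (2R,3R)-3-aryloxy-3-arylpropane-1,2-diol F1. Mitsunobu cyclodehydration (PPh3, DIAD) should close the terminal oxirane F2 with retention at the secondary carbon. Epoxy-arene Friedel–Crafts cyclisation in (CF3)2CHOH, in which the free ortho carbon of the phloroglucinol ether attacks the terminal epoxide carbon, would then form the C4–C4a bond directly and keep the C3 oxygen in place, giving 13 with the same configuration.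

2. Step 4. Elimination or decomposition of the α-triflate, or intermolecular alkylation, may outrun closure by the ortho carbon, and the cis ester may partly epimerise. The fallback sets out from 5 and 4 and comes back at 9. Ortho-selective bromination of 5 (N-bromosuccinimide, catalytic i-Pr2NH) should give 2-bromo-3,5-bis(benzyloxy)phenol F3. Opening of 4 with it under the conditions of step 3 should give the bromoaryl ether hydroxy ester F4. LiBH4 should give the diol F5, and Mitsunobu cyclodehydration the terminal oxirane F6. Bromine–lithium exchange (t-BuLi, THF, −78 °C) followed by Parham-type 5-exo-tet opening of the oxirane at its internal carbon by the aryllithium (inversion) should give 9 directly. The ester stage and the cationic closure are thereby avoided.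

3. Step 11. Electrophile 14 may self-condense through its own free C8, and 20 may be attacked at C6, so that chemo- and regioselectivity of the coupling are lost and oligomer mixtures result. The fallback sets out from 23 and 20 and comes back at 22. Coupling of the capped electrophile 23, which can no longer act as a nucleophile, with 20 (Me3SiOTf, CH2Cl2, −78 °C) should give the 8-bromo trimer F7. Radical debromination (Bu3SnH, AIBN, toluene, 90 °C) should return 22 with its C8 free for step 13.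

**Further compounds**

F1 | step 6 | (2R,3R)-3-[3,5-bis(benzyloxy)phenoxy]-3-[3,4,5-tris(benzyloxy)phenyl]propane-1,2-diol | OC[C@@H](O)[C@H](Oc1cc(OCc2ccccc2)cc(OCc2ccccc2)c1)c1cc(OCc2ccccc2)c(OCc2ccccc2)c(OCc2ccccc2)c1
F2 | step 6 | (2R)-2-{(R)-[3,5-bis(benzyloxy)phenoxy][3,4,5-tris(benzyloxy)phenyl]methyl}oxirane | C1O[C@H]1[C@H](Oc1cc(OCc2ccccc2)cc(OCc2ccccc2)c1)c1cc(OCc2ccccc2)c(OCc2ccccc2)c(OCc2ccccc2)c1
F3 | step 4 | 2-bromo-3,5-bis(benzyloxy)phenol | Oc1cc(OCc2ccccc2)cc(OCc2ccccc2)c1Br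
F4 | step 4 | ethyl (2S,3R)-3-[2-bromo-3,5-bis(benzyloxy)phenoxy]-2-hydroxy-3-[3,4,5-tris(benzyloxy)phenyl]propanoate | CCOC(=O)[C@@H](O)[C@H](Oc1cc(OCc2ccccc2)cc(OCc2ccccc2)c1Br)c1cc(OCc2ccccc2)c(OCc2ccccc2)c(OCc2ccccc2)c1
F5 | step 4 | (2R,3R)-3-[2-bromo-3,5-bis(benzyloxy)phenoxy]-3-[3,4,5-tris(benzyloxy)phenyl]propane-1,2-diol | OC[C@@H](O)[C@H](Oc1cc(OCc2ccccc2)cc(OCc2ccccc2)c1Br)c1cc(OCc2ccccc2)c(OCc2ccccc2)c(OCc2ccccc2)c1
F6 | step 4 | (2R)-2-{(R)-[2-bromo-3,5-bis(benzyloxy)phenoxy][3,4,5-tris(benzyloxy)phenyl]methyl}oxirane | C1O[C@H]1[C@H](Oc1cc(OCc2ccccc2)cc(OCc2ccccc2)c1Br)c1cc(OCc2ccccc2)c(OCc2ccccc2)c(OCc2ccccc2)c1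
F7 | step 11 | 8-bromo derivative of 22 (bromine on C8 of unit B), configuration as in 22 | O=C(O[C@@H]1[C@@H](c2c(OCc4ccccc4)cc(OCc4ccccc4)c3c2O[C@H](c2ccc(OCc4ccccc4)c(OCc4ccccc4)c2)[C@H](O)C3)c2c(OCc3ccccc3)cc(OCc3ccccc3)c([C@H]3c4c(OCc5ccccc5)cc(OCc5ccccc5)c(Br)c4O[C@H](c4cc(OCc5ccccc5)c(OCc5ccccc5)c(OCc5ccccc5)c4)[C@@H]3O)c2O[C@@H]1c1cc(OCc2ccccc2)c(OCc2ccccc2)c(OCc2ccccc2)c1)c1cc(OCc2ccccc2)c(OCc2ccccc2)c(OCc2ccccc2)c1
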